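- Read this flask by what is not yet product, because that is what a waiting time can still turn into product; the question is how fast that remainder shrinks.

all flasks: gas 0.37 mM (held); free catalyst 21 µM
- beta: substrate 1 mM; temperature 80 °C; the very flask that is asked about, followed so far
- eta: substrate 1 mM; temperature 86 °C; run made earlier
- flask: substrate 1.0 mM; temperature 80 °C; time 30 min

| run | time / min | product / % | substrate / % |
|---|---|---|---|
| beta | 2.50 | 38.7 | 60.9 |
| beta | 8.00 | 64.0 | 35.2 |
| beta | 15.0 | 71.7 | 27.3 |
| beta | 20.0 | 74.6 | 24.3 |
| beta | 30.0 | 77.7 | 19.6 |
| eta | 2.50 | 43.3 | 56.3 |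
| eta | 8.00 | 62.9 | 35.8 |
| eta | 15.0 | 69.7 | 28.4 |
| eta | 20.0 | 73.5 | 25.3 |
| eta | 30.0 | 78.9 | 20.1 |

(readings scatter by 0.5 percentage points)

- red: at 30 min add free catalyst, 100 % of the amount charged, then wait 30 min
- green: at 30 min raise the temperature by 10 K, then wait 30 min
- amber: change nothing and wait 30 min more
- teal: at 30 min take out 90 % of the product then present, then wait 30 min

- what is taken out of product is counted as made
- at the start none of the gas is in solution
- additions bring no volume worth counting

- product, in percent of the substrate first charged, at 30 min
- the option that brings most further product ("none" if no option brings more than 2 percentage points) (red / green / amber / teal / none)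
- product present, with what was taken out counted in, in percent of the substrate first charged, after amber
- product present, with what was taken out counted in, in percent of the substrate first charged, after teal

- First instants: the beta run, which is this flask followed so far, reaches 38.7 % product by 2.50 min, a pseudo-first-order constant of 0.196 min⁻¹.
- Middle: between 8.00 min and 15.0 min the beta run shows 0.0344 min⁻¹, much slower than the start. A first-order constant already allows for falling [substrate], so the beta run does not follow one exponential.
- End: [substrate] still reads 19.6 % at 30.0 min, so the flask has not stopped for want of substrate. A curve that bends like this can be replaced by its mean over the tail: the tail constant, the natural logarithm of the ratio of not-yet-product at 15.0 min and 30.0 min, divided by the time between, reads 0.01589 min⁻¹.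
- My reckoning takes 77.7 % for now, as read. The tail constant then gives 86.2 % after amber, a gain of 8.5 percentage points, above the margin.
- The mean has an error of known sign. The last stretch alone reads 0.01302 min⁻¹, lower than the mean, and gives 84.9 %. So amber lies nearer the lower figure if the constant goes on falling.
- The forecast says 78.5 % (77.5 % to 79.5 %), 85 % after amber (81.5 % to 88.5 %), 85.5 % after teal (81.5 % to 90 %), and red as best: “Extra catalyst acts directly on the limiting factor”. Its amber figure stands below my mean reckoning.
- The flask gives 78.0 % now, 85.0 % after amber and 86.1 % after teal. Best is red, with 18 points further product, against 11 points for green, 8.2 points for teal and 7 points for amber. The forecast holds, and the mean reckoning overshot amber by 1.2 points.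

    catalyst intermediate A → catalyst intermediate B (k = 1.36 s⁻¹, Ea = 84.0 kJ mol⁻¹)
    catalyst intermediate C → free catalyst + product (k = 10.9 s⁻¹, Ea = 72.0 kJ mol⁻¹)
    substrate + free catalyst ⇌ catalyst intermediate A (K = 8320 L mol⁻¹, k = 224 L mol⁻¹ s⁻¹, Ea = 46.0 kJ mol⁻¹, ΔH = −34.0 kJ mol⁻¹)
    gas ⇌ coupling partner, rate k4*(csat - [coupling partner]) (kL = 0.809 s⁻¹)
    catalyst intermediate A + product → spent catalyst (k = 27.8 L mol⁻¹ s⁻¹, Ea = 53.0 kJ mol⁻¹)
    free catalyst ⇌ dormant form (K = 9.90, k = 0.00272 s⁻¹, Ea = 103 kJ mol⁻¹, ΔH = −18.0 kJ mol⁻¹)
    coupling partner + catalyst intermediate B → catalyst intermediate C (k = 30800 L mol⁻¹ s⁻¹, Ea = 42.0 kJ mol⁻¹)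
    (constants at 80 °C)

- This flask has not come to rest at 30.0 min: 21 % substrate stands beside 78.0 % product, with free catalyst at 5.36 % of the catalyst charged. Ten times the time brings product to 97.5 % and substrate to 0.522 %, while, again in percent of the catalyst charged, spent catalyst climbs from 29.9 % to 46.9 % and dormant form drops from 64.5 % to 48.3 %. The tail constant, started from 78.0 %, gives 99.7 % there, again above the flask.
- For the neighbour left until 50 min, the tail constant gives 83.8 % from the reading at 30.0 min. That neighbour holds 83.0 %.

(The earlier runs and the new flask come from a simulation for substances that don't exist, noise included.)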